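**Plan**

Labels: ring A is the guaiacyl ring (C1–C6, O4 carries the 1,3-dihydroxypropan-2-yl group), C7–C8–C9 is the propane chain, ring B is the 2,6-dimethoxy-4-(3-hydroxypropyl)phenoxy group on C8.
Retrosynthesis: after removing the acetonide and silyl ether and tracing the 3-hydroxypropyl chain back to an allyl group, the C1–C7 bond is cut first (aryl–metal plus aldehyde), then the C8–O(ring B) ether bond, then the O4–CH ether bond on ring A.
Enabling feature: C7 is a benzylic carbinol attached to C1 of ring A, and C8 (with its aryloxy oxygen) together with C9 is a glycerate unit sold enantiopure. Both benzene rings are bought, so no ring is formed.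
Forward: methyl (S)-glycerate is silylated on O9, etherified at C8 with the ring-B phenol, reduced to the aldehyde and joined to the ring-A aryl–titanium reagent; hydroboration of the allyl group and two deprotections finish the chain.
Stereochemistry: C8 (R) comes from the (S)-glycerate through one Mitsunobu inversion; C7 (S) is set by Felkin–Anh 1,2-induction from C8 in the aryl addition.

Key step: step 6

Assumption: the four starting materials are commercial; metal alkoxides that only await aqueous work-up are not numbered, whereas species consumed by a further reagent in the same flask are.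

**Route**

Step 1
Reactants: 1 4-bromo-2-methoxyphenol; 2 2,2-dimethyl-1,3-dioxan-5-ol
Product: 3 5-(4-bromo-2-methoxyphenoxy)-2,2-dimethyl-1,3-dioxane
Conditions: PPh3, DIAD, THF, 0 °C → rt
Reagents that add atoms: none
Why: Mitsunobu etherification, in which the phenol (pKa about 10) protonates the betaine and then displaces the phosphonium-activated secondary hydroxyl of the achiral dioxanol by SN2; no stereocentre is involved.

Step 2
Reactants: 4 methyl (S)-2,2-dimethyl-1,3-dioxolane-4-carboxylate
Product: 5 methyl (S)-2,3-dihydroxypropanoate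
Conditions: Amberlyst-15 (H+ form), MeOH, rt; filter, concentrate
Reagents that add atoms: none
Why: Acid-catalysed transacetalisation passes the isopropylidene group to methanol and frees the diol, while the methyl ester is unchanged in methanol and no bond to the stereocentre is broken.

Step 3
Reactants: 5 methyl (S)-2,3-dihydroxypropanoate
Product: 6 methyl (S)-3-(tert-butyldiphenylsilyloxy)-2-hydroxypropanoate
Conditions: TBDPSCl (1.05 equiv), imidazole, CH2Cl2, 0 °C
Reagents that add atoms: tert-butyl(chloro)diphenylsilane (TBDPSCl), CC(C)(C)[Si](Cl)(c1ccccc1)c1ccccc1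
Why: Sterically controlled silylation, since the bulky silyl chloride reacts at the primary hydroxyl much faster than at the secondary hydroxyl next to the ester, and the configuration is untouched.

Step 4
Reactants: 6 methyl (S)-3-(tert-butyldiphenylsilyloxy)-2-hydroxypropanoate; 7 4-allyl-2,6-dimethoxyphenol
Product: 8 methyl (R)-2-(4-allyl-2,6-dimethoxyphenoxy)-3-(tert-butyldiphenylsilyloxy)propanoate
Conditions: PPh3, DIAD, toluene, 0 °C → rt
Reagents that add atoms: none
Why: Mitsunobu reaction, in which the phenoxide displaces the alkoxyphosphonium ion at the ester-activated secondary carbon by SN2 with inversion, turning the (S)-carbinol into the (R)-aryl ether that becomes C8.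

Step 5
Reactants: 8 methyl (R)-2-(4-allyl-2,6-dimethoxyphenoxy)-3-(tert-butyldiphenylsilyloxy)propanoate
Product: 9 (R)-2-(4-allyl-2,6-dimethoxyphenoxy)-3-(tert-butyldiphenylsilyloxy)propanal
Conditions: DIBAL-H (1.1 equiv), CH2Cl2, −78 °C; MeOH, then aq Rochelle salt; used crude
Reagents that add atoms: none
Why: Partial DIBAL-H reduction of an α-alkoxy ester, where the aluminium hemiacetal is held at −78 °C by the neighbouring oxygen and releases the aldehyde only on quench, so over-reduction and epimerisation of C8 should be avoided.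

Step 6
Reactants: 3 5-(4-bromo-2-methoxyphenoxy)-2,2-dimethyl-1,3-dioxane; 9 (R)-2-(4-allyl-2,6-dimethoxyphenoxy)-3-(tert-butyldiphenylsilyloxy)propanal
Product: 12 (1S,2R)-2-(4-allyl-2,6-dimethoxyphenoxy)-3-(tert-butyldiphenylsilyloxy)-1-[4-(2,2-dimethyl-1,3-dioxan-5-yloxy)-3-methoxyphenyl]propan-1-ol, via aryllithium 10 (not isolated), via aryltitanium triisopropoxide 11 (not isolated)
Conditions: 3 (1.5 equiv), n-BuLi, THF, −78 °C; ClTi(OiPr)3, −78 → −40 °C; then 9, −78 → 0 °C; aq NH4Cl
Reagents that add atoms: none
Why: Bromine–lithium exchange on 3 gives aryllithium 10, transmetalation with ClTi(OiPr)3 gives aryltitanium reagent 11, and its aryl group adds to the formyl carbon of 9 through an open, polar Felkin–Anh transition state, forming the C1–C7 bond and the C7 carbinol. The closest known reaction type is the non-chelation-controlled 1,2-addition of organotitanium triisopropoxides to α-alkoxy aldehydes. No ring is closed. The new stereocentre C7 is controlled by the existing C8 centre: the C8–OAr bond stands antiperiplanar to the incoming aryl group, which approaches along the Bürgi–Dunitz trajectory past the C8 hydrogen and not past the CH2OTBDPS group, so the anti (erythro) 7S,8R alcohol should predominate. The step needs anti over syn induction without chelation and without epimerisation of C8; the di-ortho-substituted aryl ether oxygen and the bulky TBDPS ether are poor donors, the Ti(OiPr)3 centre is too weak a Lewis acid to chelate, and the reagent is essentially non-basic, so the α-aryloxy aldehyde should not be enolised.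

Step 7
Reactants: 12 (1S,2R)-2-(4-allyl-2,6-dimethoxyphenoxy)-3-(tert-butyldiphenylsilyloxy)-1-[4-(2,2-dimethyl-1,3-dioxan-5-yloxy)-3-methoxyphenyl]propan-1-ol
Product: 14 (1S,2R)-3-(tert-butyldiphenylsilyloxy)-1-[4-(2,2-dimethyl-1,3-dioxan-5-yloxy)-3-methoxyphenyl]-2-[4-(3-hydroxypropyl)-2,6-dimethoxyphenoxy]propan-1-ol, via B-alkyl-9-BBN adduct 13 (not isolated)
Conditions: 9-BBN (3 equiv), THF, 0 °C → rt; then aq NaOH, 30% H2O2, 0 °C → rt
Reagents that add atoms: hydrogen peroxide, OO
Why: Hydroboration–oxidation, in which 9-BBN places boron on the terminal carbon of the allyl group (the excess tolerates the free C7 hydroxyl) and alkaline peroxide converts the C–B bond into the primary alcohol without touching C7 or C8.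

Step 8
Reactants: 14 (1S,2R)-3-(tert-butyldiphenylsilyloxy)-1-[4-(2,2-dimethyl-1,3-dioxan-5-yloxy)-3-methoxyphenyl]-2-[4-(3-hydroxypropyl)-2,6-dimethoxyphenoxy]propan-1-ol
Product: 15 (1S,2R)-1-[4-(2,2-dimethyl-1,3-dioxan-5-yloxy)-3-methoxyphenyl]-2-[4-(3-hydroxypropyl)-2,6-dimethoxyphenoxy]propane-1,3-diol
Conditions: TBAF (1.2 equiv), THF, 0 °C → rt
Reagents that add atoms: none
Why: Fluoride-mediated desilylation driven by the strong Si–F bond removes the TBDPS ether, while the acetonide, the aryl ethers and both stereocentres are inert to TBAF.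

Step 9
Reactants: 15 (1S,2R)-1-[4-(2,2-dimethyl-1,3-dioxan-5-yloxy)-3-methoxyphenyl]-2-[4-(3-hydroxypropyl)-2,6-dimethoxyphenoxy]propane-1,3-diol
Product: 16 (1S,2R)-1-[4-(1,3-dihydroxypropan-2-yloxy)-3-methoxyphenyl]-2-[4-(3-hydroxypropyl)-2,6-dimethoxyphenoxy]propane-1,3-diol
Conditions: AcOH/H2O (4:1), rt
Reagents that add atoms: none
Why: Mild aqueous acid hydrolysis of the six-membered isopropylidene acetal, with a weak acid and water (not an alcohol) as nucleophile so that the p-alkoxybenzylic C7 carbinol should not ionise, epimerise or form an ether.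

**Compound list**

1 | 4-bromo-2-methoxyphenol | COc1cc(Br)ccc1O | starting material
2 | 2,2-dimethyl-1,3-dioxan-5-ol | CC1(C)OCC(O)CO1 | starting material
3 | 5-(4-bromo-2-methoxyphenoxy)-2,2-dimethyl-1,3-dioxane | COc1cc(Br)ccc1OC1COC(C)(C)OC1 | intermediate
4 | methyl (S)-2,2-dimethyl-1,3-dioxolane-4-carboxylate | COC(=O)[C@@H]1COC(C)(C)O1 | starting material
5 | methyl (S)-2,3-dihydroxypropanoate | COC(=O)[C@@H](O)CO | intermediate
6 | methyl (S)-3-(tert-butyldiphenylsilyloxy)-2-hydroxypropanoate | COC(=O)[C@@H](O)CO[Si](c1ccccc1)(c1ccccc1)C(C)(C)C | intermediate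
7 | 4-allyl-2,6-dimethoxyphenol | C=CCc1cc(OC)c(O)c(OC)c1 | starting material
8 | methyl (R)-2-(4-allyl-2,6-dimethoxyphenoxy)-3-(tert-butyldiphenylsilyloxy)propanoate | COC(=O)[C@@H](CO[Si](c1ccccc1)(c1ccccc1)C(C)(C)C)Oc1c(OC)cc(CC=C)cc1OC | intermediate
9 | (R)-2-(4-allyl-2,6-dimethoxyphenoxy)-3-(tert-butyldiphenylsilyloxy)propanal | O=C[C@@H](CO[Si](c1ccccc1)(c1ccccc1)C(C)(C)C)Oc1c(OC)cc(CC=C)cc1OC | intermediate
10 | [4-(2,2-dimethyl-1,3-dioxan-5-yloxy)-3-methoxyphenyl]lithium | COc1cc([Li])ccc1OC1COC(C)(C)OC1 | intermediate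
11 | [4-(2,2-dimethyl-1,3-dioxan-5-yloxy)-3-methoxyphenyl]titanium triisopropoxide | COc1cc([Ti](OC(C)C)(OC(C)C)OC(C)C)ccc1OC1COC(C)(C)OC1 | intermediate
12 | (1S,2R)-2-(4-allyl-2,6-dimethoxyphenoxy)-3-(tert-butyldiphenylsilyloxy)-1-[4-(2,2-dimethyl-1,3-dioxan-5-yloxy)-3-methoxyphenyl]propan-1-ol | COc1cc([C@H](O)[C@@H](CO[Si](c3ccccc3)(c3ccccc3)C(C)(C)C)Oc2c(OC)cc(CC=C)cc2OC)ccc1OC1COC(C)(C)OC1 | intermediate
13 | 9-[3-(ring-B aryl)propyl]-9-borabicyclo[3.3.1]nonane adduct of 12 (boron on the terminal carbon of the former allyl group) | COc1cc([C@H](O)[C@@H](CO[Si](c3ccccc3)(c3ccccc3)C(C)(C)C)Oc2c(OC)cc(CCCB4C5CCCC4CCC5)cc2OC)ccc1OC1COC(C)(C)OC1 | intermediate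
14 | (1S,2R)-3-(tert-butyldiphenylsilyloxy)-1-[4-(2,2-dimethyl-1,3-dioxan-5-yloxy)-3-methoxyphenyl]-2-[4-(3-hydroxypropyl)-2,6-dimethoxyphenoxy]propan-1-ol | COc1cc([C@H](O)[C@@H](CO[Si](c3ccccc3)(c3ccccc3)C(C)(C)C)Oc2c(OC)cc(CCCO)cc2OC)ccc1OC1COC(C)(C)OC1 | intermediate
15 | (1S,2R)-1-[4-(2,2-dimethyl-1,3-dioxan-5-yloxy)-3-methoxyphenyl]-2-[4-(3-hydroxypropyl)-2,6-dimethoxyphenoxy]propane-1,3-diol | COc1cc([C@H](O)[C@@H](CO)Oc2c(OC)cc(CCCO)cc2OC)ccc1OC1COC(C)(C)OC1 | intermediate
16 | (1S,2R)-1-[4-(1,3-dihydroxypropan-2-yloxy)-3-methoxyphenyl]-2-[4-(3-hydroxypropyl)-2,6-dimethoxyphenoxy]propane-1,3-diol (CNP0324330.1) | COc1cc([C@H](O)[C@@H](CO)Oc2c(OC)cc(CCCO)cc2OC)ccc1OC(CO)CO | target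

**Step count and risks**

Total steps: 9. Longest linear sequence: 8 steps (4 → 16, steps 2–9); the ring-A branch (step 1) joins at step 6.

Most likely to fail:

1. Step 6 – insufficient facial selectivity or erosion of C8. If part of the addition runs through a chelated geometry, or the aldehyde enolises before it is consumed, the syn (threo) C7 epimer or the C8 epimer would contaminate 12. The fallback sets out from ester 8 and comes back to the route at 12. Ester 8 would be treated with MeNHOMe·HCl and i-PrMgCl (THF, −20 °C) to give the Weinreb amide (R)-2-(4-allyl-2,6-dimethoxyphenoxy)-3-(tert-butyldiphenylsilyloxy)-N-methoxy-N-methylpropanamide F1. Aryllithium 10 (from 3 and n-BuLi, THF, −78 °C) would add once to F1 and, after work-up, give the aryl ketone (R)-2-(4-allyl-2,6-dimethoxyphenoxy)-3-(tert-butyldiphenylsilyloxy)-1-[4-(2,2-dimethyl-1,3-dioxan-5-yloxy)-3-methoxyphenyl]propan-1-one F2. Reduction of F2 with Zn(BH4)2 (Et2O, −20 °C) should then proceed under chelation control: the strongly Lewis acidic zinc binds the carbonyl and the C8 aryloxy oxygen, and hydride enters from the face carrying the C8 hydrogen, which leads to the same anti alcohol 12. In this variant the C1–C7 bond arises by acylation, the sensitive aldehyde is avoided, and C7 is set by hydride delivery.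

2. Step 4 – slow displacement by the di-ortho-substituted phenol. The hindered phenoxide may attack the alkoxyphosphonium ion too slowly, so that alkylation of the reduced azodicarboxylate or elimination to the β-silyloxy acrylate takes over. The fallback sets out from hydroxy ester 6 and comes back at 8. Compound 6 would be converted with Tf2O and 2,6-lutidine (CH2Cl2, −78 °C) into methyl (S)-3-(tert-butyldiphenylsilyloxy)-2-(trifluoromethylsulfonyloxy)propanoate F3, which would be used cold and treated with the caesium phenoxide of 7 (Cs2CO3, MeCN, 0 °C). SN2 displacement of an α-triflyloxy ester by a phenoxide proceeds with inversion and should give the same (R)-ether 8 without a phosphorus-based activating group.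

3. Step 5 – over-reduction or loss of configurational purity at C8. The hemiacetal may collapse before the quench and be reduced further, and the α-aryloxy aldehyde may epimerise during a slow work-up. The fallback sets out from ester 8 and comes back at 9. Ester 8 would be reduced fully with excess DIBAL-H (CH2Cl2, −78 → 0 °C) to the stable primary alcohol (S)-2-(4-allyl-2,6-dimethoxyphenoxy)-3-(tert-butyldiphenylsilyloxy)propan-1-ol F4, which can be purified and stored. Oxidation of F4 with Dess–Martin periodinane and NaHCO3 (CH2Cl2, 0 °C) under neutral conditions should then give aldehyde 9, to be filtered and used at once in step 6.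

**Further compounds**

F1 | step 6 | (R)-2-(4-allyl-2,6-dimethoxyphenoxy)-3-(tert-butyldiphenylsilyloxy)-N-methoxy-N-methylpropanamide | CON(C)C(=O)[C@@H](CO[Si](c1ccccc1)(c1ccccc1)C(C)(C)C)Oc1c(OC)cc(CC=C)cc1OC
F2 | step 6 | (R)-2-(4-allyl-2,6-dimethoxyphenoxy)-3-(tert-butyldiphenylsilyloxy)-1-[4-(2,2-dimethyl-1,3-dioxan-5-yloxy)-3-methoxyphenyl]propan-1-one | COc1cc(C(=O)[C@@H](CO[Si](c3ccccc3)(c3ccccc3)C(C)(C)C)Oc2c(OC)cc(CC=C)cc2OC)ccc1OC1COC(C)(C)OC1
F3 | step 4 | methyl (S)-3-(tert-butyldiphenylsilyloxy)-2-(trifluoromethylsulfonyloxy)propanoate | COC(=O)[C@@H](OS(=O)(=O)C(F)(F)F)CO[Si](c1ccccc1)(c1ccccc1)C(C)(C)C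
F4 | step 5 | (S)-2-(4-allyl-2,6-dimethoxyphenoxy)-3-(tert-butyldiphenylsilyloxy)propan-1-ol | OC[C@@H](CO[Si](c1ccccc1)(c1ccccc1)C(C)(C)C)Oc1c(OC)cc(CC=C)cc1OC
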